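**Plan**
- Retrosynthesis: take off the two silyl ethers and the C8 ketone oxidation state, cut the C19–O ester, then C11=C12 (C25 ylide + ring A lactol), C8–C9 (alkenyl–aldehyde coupling), C11'=C12' (C15 ylide + C10 dialdehyde) and, inside ring B, C1'–C6'.
- Enabling feature: ring B is an α-ionone-type ring (C1' = CMe2, C3' = carbinol, C4'=C5' with the methyl on C5', C6' = CH carrying the polyene), so the C1'–C6' bond and the C6' centre can come from a cation–olefin closure of an acyclic acetoxy trienone.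
- Forward: ring B is closed first (step 7) and grown C13 → C15 → C25; ring A is taken intact from ketoisophorone and given C7–C11 and C19 as a butenolide-derived lactol; the halves meet at C11=C12, followed by C19 ester, C8 ketone and desilylation.
- Stereochemistry: C3' from (R)-epichlorohydrin; C6' relayed from C3' in the chair of the ring closure; C3 from asymmetric transfer hydrogenation; C5'=C6' from syn-carboalumination, C9=C10 from the butenolide ring, the remaining alkenes from Heck and Wittig steps with E preference.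

Key step: step 7

Remark: carotenoid locants are used (unprimed = ring A half, primed = ring B half, C19 = the CH2O carbon on C9); the C8 carbinol made in step 19 is carried as an epimer mixture because step 23 oxidises it; 16, 28, 31 and 36 are taken as purchasable.

**Route**

Step 1
Reactants: 1 (R)-epichlorohydrin; 2 isopropenylmagnesium bromide
Product: 3 (2R)-1-chloro-4-methylpent-4-en-2-ol
Conditions: CuI (10 mol%), THF, −40 to −20 °C; aq. NH4Cl
Reagents that add atoms: none
Why: Copper-catalysed Grignard opening of the epoxide at its unsubstituted carbon (SN2) leaves the stereocentre of 1 untouched, so the chlorohydrin carries the configuration that becomes C3'.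

Step 2
Reactants: 3 (2R)-1-chloro-4-methylpent-4-en-2-ol
Product: 4 (2R)-2-(2-methylprop-2-en-1-yl)oxirane
Conditions: NaOH (powder), Et2O, rt
Reagents that add atoms: none
Why: Intramolecular Williamson displacement of chloride by the alkoxide re-forms the epoxide on the other side of the carbinol carbon without touching the stereocentre.

Step 3
Reactants: 4 (2R)-2-(2-methylprop-2-en-1-yl)oxirane; 5 lithium acetylide ethylenediamine complex (LiC≡CH·H2NCH2CH2NH2)
Product: 6 (4R)-2-methylhept-1-en-6-yn-4-ol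
Conditions: DMSO, 0 °C to rt
Reagents that add atoms: none
Why: SN2 opening of the terminal epoxide by the acetylide at the CH2 carbon should give the homopropargylic alcohol with the carbinol configuration retained.

Step 4
Reactants: 6 (4R)-2-methylhept-1-en-6-yn-4-ol
Product: 8 (1E,4R)-1-iodo-2,6-dimethylhepta-1,6-dien-4-ol, via alkenylalane 7 (not isolated)
Conditions: Me3Al (3 equiv), Cp2ZrCl2 (25 mol%), CH2Cl2, 0 °C to rt; then I2, THF, −30 to 0 °C
Reagents that add atoms: trimethylaluminium (C[Al](C)C); iodine ([I][I])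
Why: Negishi zirconium-catalysed carboalumination adds CH3 and Al syn across the terminal alkyne with the methyl on the internal carbon, and iodinolysis with retention gives the (E)-iodoalkene that fixes the C5'=C6' geometry, the 1,1-disubstituted alkene being inert.

Step 5
Reactants: 8 (1E,4R)-1-iodo-2,6-dimethylhepta-1,6-dien-4-ol
Product: 9 (1E,4R)-1-iodo-2,6-dimethylhepta-1,6-dien-4-yl acetate
Conditions: Ac2O, pyridine, DMAP (cat.), CH2Cl2, 0 °C to rt
Reagents that add atoms: acetic anhydride (CC(=O)OC(C)=O)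
Why: DMAP-catalysed acylation of the secondary alcohol installs an ester that tolerates H3PO4 and, being homoallylic to both alkenes, has no easy ionization path.

Step 6
Reactants: 9 (1E,4R)-1-iodo-2,6-dimethylhepta-1,6-dien-4-yl acetate; 10 but-3-en-2-one
Product: 11 (3E,5E,8R)-6,10-dimethyl-2-oxoundeca-3,5,10-trien-8-yl acetate
Conditions: Pd(OAc)2 (5 mol%), NaHCO3, Bu4NCl, DMF, rt to 40 °C
Reagents that add atoms: none
Why: Heck coupling under Jeffery conditions (oxidative addition into the C–I bond with retention, syn insertion of the enone, syn β-hydride elimination) should give the (3E,5E)-dienone, with the homoallylic acetate and the isolated isopropenyl group as spectators.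

Step 7
Reactants: 11 (3E,5E,8R)-6,10-dimethyl-2-oxoundeca-3,5,10-trien-8-yl acetate
Product: 12 (1R,4R)-3,5,5-trimethyl-4-[(1E)-3-oxobut-1-en-1-yl]cyclohex-2-en-1-yl acetate [(3R,6R)-3-acetoxy-α-ionone]
Conditions: 85% H3PO4, toluene, 20–30 °C; ice/NaHCO3
Reagents that add atoms: none
Why: The acid protonates the isopropenyl CH2 to give the tertiary C1' cation, C6' of the (E)-C5'=C6' alkene adds to it, and the tertiary C5' cation then loses a C4' proton. The closest known reaction is the Brønsted acid cyclization of pseudoionone to α-ionone, a cation–olefin cyclization. Ring B closes through a chair-like six-membered transition state, 6-endo-trig with respect to the C5'=C6' alkene. The new C6' centre is controlled by the C3' acetoxy centre, which should sit equatorial to avoid the axial C1' methyl, while the E geometry of C5'=C6' places the dienone chain equatorial, so the 3',6'-trans (3R,6R) ring is expected. The step needs proton loss toward C4' (α) and not toward C6' (β), which kinetic H3PO4 conditions favour, and it needs the ester to stay bound, which its homoallylic position relative to the initiating alkene and its equatorial position away from the C5' cation should secure.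

Step 8
Reactants: 12 (3R,6R)-3-acetoxy-α-ionone; 13 vinylmagnesium bromide
Product: 14 (1R,4R)-4-[(1E)-3-hydroxy-3-methylpenta-1,4-dien-1-yl]-3,5,5-trimethylcyclohex-2-en-1-yl acetate (both epimers at the new carbinol carbon)
Conditions: CeCl3 (anhydrous), THF, −78 °C; aq. NH4Cl
Reagents that add atoms: none
Why: Organocerium 1,2-addition to the enone carbonyl is faster than attack on the acetate or deprotonation at C6', and the new tertiary centre is lost in the next step.

Step 9
Reactants: 14 the vinyl carbinol acetate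
Product: 15 {(2E,4E)-5-[(1R,4R)-4-acetoxy-2,6,6-trimethylcyclohex-2-en-1-yl]-3-methylpenta-2,4-dien-1-yl}triphenylphosphonium bromide
Conditions: PPh3·HBr, MeOH/CH2Cl2, 0 °C to rt; recrystallisation
Reagents that add atoms: triphenylphosphine hydrobromide ([Br-].c1ccccc1[PH+](c1ccccc1)c1ccccc1)
Why: Acid ionization of the doubly allylic tertiary alcohol and SN1 capture of the pentadienyl cation by PPh3 at the unhindered terminal carbon (allylic transposition, the standard ionone-to-C15 Wittig salt sequence) should give mainly the 9'E salt, the electron-poor allylic acetate at C3' resisting ionization.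

Step 10
Reactants: 15 the C15 phosphonium bromide; 16 (2E,4E,6E)-2,7-dimethylocta-2,4,6-trienedial (in excess)
Product: 19 (2E,4E,6E,8E,10E,12E)-13-[(1R,4R)-4-hydroxy-2,6,6-trimethylcyclohex-2-en-1-yl]-2,7,11-trimethyltrideca-2,4,6,8,10,12-hexaenal, via ylide 17 (not isolated), via acetoxy aldehyde 18 (not isolated)
Conditions: NaOMe, CH2Cl2/MeOH, 0 °C to rt; then more NaOMe/MeOH, rt
Reagents that add atoms: none
Why: Wittig olefination of one formyl group by the semi-stabilised ylide forms C11'=C12' (its hindered Z isomer should isomerise to E on warming or be removed on crystallisation), and methoxide then removes the acetate by transesterification.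

Step 11
Reactants: 19 the C25 hydroxy aldehyde
Product: 20 (2E,4E,6E,8E,10E,12E)-13-[(1R,4R)-4-{[tert-butyl(dimethyl)silyl]oxy}-2,6,6-trimethylcyclohex-2-en-1-yl]-2,7,11-trimethyltrideca-2,4,6,8,10,12-hexaenal
Conditions: TBSCl, imidazole, DMF, rt
Reagents that add atoms: tert-butyldimethylsilyl chloride (CC(C)(C)[Si](C)(C)Cl)
Why: Imidazole-promoted silylation of the secondary alcohol gives an ether that fluoride can remove at the end without touching the C19 ester.

Step 12
Reactants: 20 the C25 silyloxy aldehyde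
Product: 21 (2E,4E,6E,8E,10E,12E)-13-[(1R,4R)-4-{[tert-butyl(dimethyl)silyl]oxy}-2,6,6-trimethylcyclohex-2-en-1-yl]-2,7,11-trimethyltrideca-2,4,6,8,10,12-hexaen-1-ol
Conditions: NaBH4, EtOH/THF, 0 °C
Reagents that add atoms: none
Why: Borohydride 1,2-reduction of the polyenal gives the primary allylic alcohol.

Step 13
Reactants: 21 the C25 alcohol
Product: 22 {(2E,4E,6E,8E,10E,12E)-13-[(1R,4R)-4-{[tert-butyl(dimethyl)silyl]oxy}-2,6,6-trimethylcyclohex-2-en-1-yl]-2,7,11-trimethyltrideca-2,4,6,8,10,12-hexaen-1-yl}triphenylphosphonium bromide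
Conditions: PPh3·HBr, CH2Cl2, 0 °C
Reagents that add atoms: triphenylphosphine hydrobromide ([Br-].c1ccccc1[PH+](c1ccccc1)c1ccccc1)
Why: The polyenyl primary alcohol ionizes under very mild acid and PPh3 traps the delocalised cation at the terminal carbon (SN1, the usual preparation of apocarotenyl Wittig salts), the short contact in an aprotic solvent sparing the silyl ether.

Step 14
Reactants: 23 ketoisophorone (2,6,6-trimethylcyclohex-2-ene-1,4-dione)
Product: 24 (4S)-4-hydroxy-2,6,6-trimethylcyclohex-2-en-1-one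
Conditions: RuCl(p-cymene)[(S,S)-TsDPEN] (0.5 mol%), KOH (cat.), i-PrOH, rt
Reagents that add atoms: none
Why: Noyori asymmetric transfer hydrogenation reduces the less hindered C4 carbonyl, the chiral Ru–H/N–H catalyst delivering hydride to one face with the alkene in the role of the aryl group; the ligand antipode is the one expected to give the 4S carbinol, which becomes C3 (3R in the target).

Step 15
Reactants: 24 (4S)-4-hydroxy-2,6,6-trimethylcyclohex-2-en-1-one
Product: 25 (4S)-4-{[tert-butyl(dimethyl)silyl]oxy}-2,6,6-trimethylcyclohex-2-en-1-one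
Conditions: TBSCl, imidazole, DMF, rt
Reagents that add atoms: tert-butyldimethylsilyl chloride (CC(C)(C)[Si](C)(C)Cl)
Why: Standard silylation of the secondary allylic alcohol.

Step 16
Reactants: 25 the silyloxy enone
Product: 27 (4R)-4-{[tert-butyl(dimethyl)silyl]oxy}-2,6,6-trimethylcyclohex-1-en-1-yl trifluoromethanesulfonate, via lithium enolate 26 (not isolated)
Conditions: Li[HB(s-Bu)3], THF, −78 °C; then PhNTf2, −78 to 0 °C
Reagents that add atoms: N-phenylbis(trifluoromethanesulfonimide) (O=S(=O)(N(c1ccccc1)S(=O)(=O)C(F)(F)F)C(F)(F)F)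
Why: Conjugate hydride addition to the β-unsubstituted enone (1,2-attack is blocked by the gem-dimethyl group) gives the tetrasubstituted enolate regiospecifically and O-triflation traps it; the descriptor changes from S to R only because the priorities change.

Step 17
Reactants: 27 the enol triflate; 28 2-[(E)-2-ethoxyethenyl]-4,4,5,5-tetramethyl-1,3,2-dioxaborolane
Product: 29 tert-butyl({(1R)-4-[(E)-2-ethoxyethenyl]-3,5,5-trimethylcyclohex-3-en-1-yl}oxy)dimethylsilane
Conditions: Pd(dppf)Cl2 (5 mol%), K3PO4, 1,4-dioxane/H2O, 80 °C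
Reagents that add atoms: none
Why: Suzuki–Miyaura coupling of the enol triflate with the alkenylboronate installs C7 and C8 as a masked acetaldehyde.

Step 18
Reactants: 29 the dienyl ethyl ether
Product: 30 2-[(4R)-4-{[tert-butyl(dimethyl)silyl]oxy}-2,6,6-trimethylcyclohex-1-en-1-yl]acetaldehyde
Conditions: (CO2H)2 (cat.), THF/H2O, rt
Reagents that add atoms: water (O)
Why: Mild acid hydrolysis of the enol ether by kinetic protonation at C7 should give the β,γ-unsaturated aldehyde without moving the ring alkene into conjugation or cleaving the silyl ether.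

Step 19
Reactants: 30 the ring A acetaldehyde; 31 4-bromofuran-2(5H)-one
Product: 32 4-{2-[(4R)-4-{[tert-butyl(dimethyl)silyl]oxy}-2,6,6-trimethylcyclohex-1-en-1-yl]-1-hydroxyethyl}furan-2(5H)-one (both carbinol epimers)
Conditions: CrCl2 (4 equiv), NiCl2 (2 mol%), DMF, rt
Reagents that add atoms: none
Why: Nozaki–Hiyama–Kishi coupling, in which zerovalent nickel inserts into the vinylic C–Br bond and the derived alkenylchromium species adds to the aldehyde chemoselectively, forms C8–C9 while tolerating the lactone and the enolizable aldehyde.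

Step 20
Reactants: 32 the carbinol butenolide
Product: 33 4-{2-[(4R)-4-{[tert-butyl(dimethyl)silyl]oxy}-2,6,6-trimethylcyclohex-1-en-1-yl]-1-hydroxyethyl}-2,5-dihydrofuran-2-ol (diastereomer mixture)
Conditions: i-Bu2AlH (3 equiv), CH2Cl2, −78 °C; aq. potassium sodium tartrate
Reagents that add atoms: none
Why: Low-temperature aluminium hydride reduction stops at the aluminium hemiacetal, giving the lactol in which the ring holds C19 and C11 cis across C9=C10.

Step 21
Reactants: 22 the C25 phosphonium bromide; 33 the ring A lactol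
Product: 35 (3R,3'R,6'R)-3,3'-bis{[tert-butyl(dimethyl)silyl]oxy}-7,8-dihydro-β,ε-carotene-8,19-diol (all-E, C8 epimers), via ylide 34 (not isolated)
Conditions: NaOMe, CH2Cl2/MeOH, −20 °C to rt; then EtOAc, 50 °C
Reagents that add atoms: none
Why: Wittig olefination of the lactol through its ring-opened (Z)-4-hydroxy-enal form makes C11=C12 and frees C19–OH, the C9=C10 geometry (C19 cis to C11) being inherited from the butenolide ring and the hindered 11Z isomer expected to isomerise to E on gentle warming.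

Step 22
Reactants: 35 the 8,19-diol; 36 (2E)-oct-2-enoic acid
Product: 37 (3R,3'R,6'R)-3,3'-bis{[tert-butyl(dimethyl)silyl]oxy}-8-hydroxy-7,8-dihydro-β,ε-caroten-19-yl (2E)-oct-2-enoate
Conditions: i-PrN=C=N-i-Pr, DMAP (cat.), CH2Cl2, −20 to 0 °C
Reagents that add atoms: none
Why: Steglich esterification should acylate the primary allylic C19–OH much faster than the secondary C8–OH flanked by the ring A methylene and the quaternary C9, and it avoids the ketene route that could deconjugate the enoate.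

Step 23
Reactants: 37 the C8 carbinol ester
Product: 38 (3R,3'R,6'R)-3,3'-bis{[tert-butyl(dimethyl)silyl]oxy}-8-oxo-7,8-dihydro-β,ε-caroten-19-yl (2E)-oct-2-enoate
Conditions: MnO2 (activated, excess), CH2Cl2, rt
Reagents that add atoms: none
Why: MnO2 oxidises the polyene-conjugated allylic C8 alcohol to the ketone under neutral conditions, converging both epimers while the silyl ethers, the ester and the C7 methylene stay untouched.

Step 24
Reactants: 38 the bis-silyl ether
Product: 39 (3R,3'R,6'R)-3,3'-dihydroxy-8-oxo-7,8-dihydro-β,ε-caroten-19-yl (2E)-oct-2-enoate (CNP0344057.1)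
Conditions: HF·pyridine, pyridine, THF, 0 °C to rt
Reagents that add atoms: none
Why: Buffered fluoride cleavage of both silyl ethers should leave the allylic C19 enoate, the polyenone and the acid-sensitive allylic C3' carbinol intact.

**Compound list**
1 | (R)-epichlorohydrin | ClC[C@H]1CO1 | starting material
2 | isopropenylmagnesium bromide | CC(=C)[Mg]Br | starting material
3 | (2R)-1-chloro-4-methylpent-4-en-2-ol | ClC[C@H](O)CC(C)=C | intermediate
4 | (2R)-2-(2-methylprop-2-en-1-yl)oxirane | C=C(C)C[C@@H]1CO1 | intermediate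
5 | lithium acetylide ethylenediamine complex | [Li]C#C.NCCN | starting material
6 | (4R)-2-methylhept-1-en-6-yn-4-ol | C=C(C)C[C@@H](O)CC#C | intermediate
7 | dimethyl[(1E,4R)-4-(dimethylalumanyloxy)-2,6-dimethylhepta-1,6-dien-1-yl]alumane (alkenylalane) | C=C(C)C[C@@H](O[Al](C)C)C/C(C)=C/[Al](C)C | intermediate (not isolated)
8 | (1E,4R)-1-iodo-2,6-dimethylhepta-1,6-dien-4-ol | C=C(C)C[C@@H](O)C/C(C)=C/I | intermediate
9 | (1E,4R)-1-iodo-2,6-dimethylhepta-1,6-dien-4-yl acetate | C=C(C)C[C@@H](OC(C)=O)C/C(C)=C/I | intermediate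
10 | but-3-en-2-one | CC(=O)C=C | starting material
11 | (3E,5E,8R)-6,10-dimethyl-2-oxoundeca-3,5,10-trien-8-yl acetate | C=C(C)C[C@@H](OC(C)=O)C/C(C)=C/C=C/C(C)=O | intermediate
12 | (1R,4R)-3,5,5-trimethyl-4-[(1E)-3-oxobut-1-en-1-yl]cyclohex-2-en-1-yl acetate, (3R,6R)-3-acetoxy-α-ionone | CC(=O)/C=C/[C@H]1C(C)=C[C@H](OC(C)=O)CC1(C)C | intermediate
13 | vinylmagnesium bromide | C=C[Mg]Br | starting material
14 | (1R,4R)-4-[(1E)-3-hydroxy-3-methylpenta-1,4-dien-1-yl]-3,5,5-trimethylcyclohex-2-en-1-yl acetate (carbinol epimers) | C=CC(C)(O)/C=C/[C@H]1C(C)=C[C@H](OC(C)=O)CC1(C)C | intermediate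
15 | {(2E,4E)-5-[(1R,4R)-4-acetoxy-2,6,6-trimethylcyclohex-2-en-1-yl]-3-methylpenta-2,4-dien-1-yl}triphenylphosphonium bromide | c1ccccc1[P+](c1ccccc1)(c1ccccc1)C/C=C(C)/C=C/[C@H]1C(C)=C[C@H](OC(C)=O)CC1(C)C.[Br-] | intermediate
16 | (2E,4E,6E)-2,7-dimethylocta-2,4,6-trienedial | O=C/C(C)=C/C=C/C=C(C)/C=O | starting material
17 | ylide of 15, {(2E,4E)-5-[(1R,4R)-4-acetoxy-2,6,6-trimethylcyclohex-2-en-1-yl]-3-methylpenta-2,4-dien-1-ylidene}triphenylphosphorane | c1ccccc1P(c1ccccc1)(c1ccccc1)=C/C=C(C)/C=C/[C@H]1C(C)=C[C@H](OC(C)=O)CC1(C)C | intermediate (not isolated)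
18 | (1R,4R)-3,5,5-trimethyl-4-[(1E,3E,5E,7E,9E,11E)-3,7,12-trimethyl-13-oxotrideca-1,3,5,7,9,11-hexaen-1-yl]cyclohex-2-en-1-yl acetate (C25 acetoxy aldehyde) | O=C/C(C)=C/C=C/C=C(C)/C=C/C=C(C)/C=C/[C@H]1C(C)=C[C@H](OC(C)=O)CC1(C)C | intermediate (not isolated)
19 | (2E,4E,6E,8E,10E,12E)-13-[(1R,4R)-4-hydroxy-2,6,6-trimethylcyclohex-2-en-1-yl]-2,7,11-trimethyltrideca-2,4,6,8,10,12-hexaenal | O=C/C(C)=C/C=C/C=C(C)/C=C/C=C(C)/C=C/[C@H]1C(C)=C[C@H](O)CC1(C)C | intermediate
20 | (2E,4E,6E,8E,10E,12E)-13-[(1R,4R)-4-{[tert-butyl(dimethyl)silyl]oxy}-2,6,6-trimethylcyclohex-2-en-1-yl]-2,7,11-trimethyltrideca-2,4,6,8,10,12-hexaenal | O=C/C(C)=C/C=C/C=C(C)/C=C/C=C(C)/C=C/[C@H]1C(C)=C[C@H](O[Si](C)(C)C(C)(C)C)CC1(C)C | intermediate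
21 | (2E,4E,6E,8E,10E,12E)-13-[(1R,4R)-4-{[tert-butyl(dimethyl)silyl]oxy}-2,6,6-trimethylcyclohex-2-en-1-yl]-2,7,11-trimethyltrideca-2,4,6,8,10,12-hexaen-1-ol | OC/C(C)=C/C=C/C=C(C)/C=C/C=C(C)/C=C/[C@H]1C(C)=C[C@H](O[Si](C)(C)C(C)(C)C)CC1(C)C | intermediate
22 | {(2E,4E,6E,8E,10E,12E)-13-[(1R,4R)-4-{[tert-butyl(dimethyl)silyl]oxy}-2,6,6-trimethylcyclohex-2-en-1-yl]-2,7,11-trimethyltrideca-2,4,6,8,10,12-hexaen-1-yl}triphenylphosphonium bromide | c1ccccc1[P+](c1ccccc1)(c1ccccc1)C/C(C)=C/C=C/C=C(C)/C=C/C=C(C)/C=C/[C@H]1C(C)=C[C@H](O[Si](C)(C)C(C)(C)C)CC1(C)C.[Br-] | intermediate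
23 | ketoisophorone (2,6,6-trimethylcyclohex-2-ene-1,4-dione) | CC1=CC(=O)CC(C)(C)C1=O | starting material
24 | (4S)-4-hydroxy-2,6,6-trimethylcyclohex-2-en-1-one | CC1=C[C@@H](O)CC(C)(C)C1=O | intermediate
25 | (4S)-4-{[tert-butyl(dimethyl)silyl]oxy}-2,6,6-trimethylcyclohex-2-en-1-one | CC1=C[C@@H](O[Si](C)(C)C(C)(C)C)CC(C)(C)C1=O | intermediate
26 | lithium (4R)-4-{[tert-butyl(dimethyl)silyl]oxy}-2,6,6-trimethylcyclohex-1-en-1-olate | CC1=C(O[Li])C(C)(C)C[C@H](O[Si](C)(C)C(C)(C)C)C1 | intermediate (not isolated)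
27 | (4R)-4-{[tert-butyl(dimethyl)silyl]oxy}-2,6,6-trimethylcyclohex-1-en-1-yl trifluoromethanesulfonate | CC1=C(OS(=O)(=O)C(F)(F)F)C(C)(C)C[C@H](O[Si](C)(C)C(C)(C)C)C1 | intermediate
28 | 2-[(E)-2-ethoxyethenyl]-4,4,5,5-tetramethyl-1,3,2-dioxaborolane | CCO/C=C/B1OC(C)(C)C(C)(C)O1 | starting material
29 | tert-butyl({(1R)-4-[(E)-2-ethoxyethenyl]-3,5,5-trimethylcyclohex-3-en-1-yl}oxy)dimethylsilane | CCO/C=C/C1=C(C)C[C@@H](O[Si](C)(C)C(C)(C)C)CC1(C)C | intermediate
30 | 2-[(4R)-4-{[tert-butyl(dimethyl)silyl]oxy}-2,6,6-trimethylcyclohex-1-en-1-yl]acetaldehyde | O=CCC1=C(C)C[C@@H](O[Si](C)(C)C(C)(C)C)CC1(C)C | intermediate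
31 | 4-bromofuran-2(5H)-one | O=C1C=C(Br)CO1 | starting material
32 | 4-{2-[(4R)-4-{[tert-butyl(dimethyl)silyl]oxy}-2,6,6-trimethylcyclohex-1-en-1-yl]-1-hydroxyethyl}furan-2(5H)-one (carbinol epimers) | O=C1C=C(C(O)CC2=C(C)C[C@@H](O[Si](C)(C)C(C)(C)C)CC2(C)C)CO1 | intermediate
33 | 4-{2-[(4R)-4-{[tert-butyl(dimethyl)silyl]oxy}-2,6,6-trimethylcyclohex-1-en-1-yl]-1-hydroxyethyl}-2,5-dihydrofuran-2-ol (diastereomer mixture) | OC1C=C(C(O)CC2=C(C)C[C@@H](O[Si](C)(C)C(C)(C)C)CC2(C)C)CO1 | intermediate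
34 | ylide of 22, {(2E,4E,6E,8E,10E,12E)-13-[(1R,4R)-4-{[tert-butyl(dimethyl)silyl]oxy}-2,6,6-trimethylcyclohex-2-en-1-yl]-2,7,11-trimethyltrideca-2,4,6,8,10,12-hexaen-1-ylidene}triphenylphosphorane | c1ccccc1P(c1ccccc1)(c1ccccc1)=C/C(C)=C/C=C/C=C(C)/C=C/C=C(C)/C=C/[C@H]1C(C)=C[C@H](O[Si](C)(C)C(C)(C)C)CC1(C)C | intermediate (not isolated)
35 | (3R,3'R,6'R)-3,3'-bis{[tert-butyl(dimethyl)silyl]oxy}-7,8-dihydro-β,ε-carotene-8,19-diol (all-E; ring A–CH2–CH(OH)–C(CH2OH)=CH–polyene–ring B; C8 epimers) | OC\C(=C/C=C/C(C)=C/C=C/C=C(C)/C=C/C=C(C)/C=C/[C@H]1C(C)=C[C@H](O[Si](C)(C)C(C)(C)C)CC1(C)C)C(O)CC1=C(C)C[C@@H](O[Si](C)(C)C(C)(C)C)CC1(C)C | intermediate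
36 | (2E)-oct-2-enoic acid | CCCCC/C=C/C(=O)O | starting material
37 | (3R,3'R,6'R)-3,3'-bis{[tert-butyl(dimethyl)silyl]oxy}-8-hydroxy-7,8-dihydro-β,ε-caroten-19-yl (2E)-oct-2-enoate (C8 epimers) | CCCCC/C=C/C(=O)OC\C(=C/C=C/C(C)=C/C=C/C=C(C)/C=C/C=C(C)/C=C/[C@H]1C(C)=C[C@H](O[Si](C)(C)C(C)(C)C)CC1(C)C)C(O)CC1=C(C)C[C@@H](O[Si](C)(C)C(C)(C)C)CC1(C)C | intermediate
38 | (3R,3'R,6'R)-3,3'-bis{[tert-butyl(dimethyl)silyl]oxy}-8-oxo-7,8-dihydro-β,ε-caroten-19-yl (2E)-oct-2-enoate | CCCCC/C=C/C(=O)OC\C(=C/C=C/C(C)=C/C=C/C=C(C)/C=C/C=C(C)/C=C/[C@H]1C(C)=C[C@H](O[Si](C)(C)C(C)(C)C)CC1(C)C)C(=O)CC1=C(C)C[C@@H](O[Si](C)(C)C(C)(C)C)CC1(C)C | intermediate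
39 | (3R,3'R,6'R)-3,3'-dihydroxy-8-oxo-7,8-dihydro-β,ε-caroten-19-yl (2E)-oct-2-enoate (CNP0344057.1) | CCCCC/C=C/C(=O)OC\C(=C/C=C/C(C)=C/C=C/C=C(C)/C=C/C=C(C)/C=C/[C@H]1C(C)=C[C@H](O)CC1(C)C)C(=O)CC1=C(C)C[C@@H](O)CC1(C)C | target

**Totals and risks**
Total step count: 24. Longest linear sequence: 17 steps (steps 1–13, then 21–24); the ring A branch (steps 14–20) joins at step 21.

Step 7 (ring closure). The C5' cation may lose a proton toward C6' or the methyl group, the ester may ionize once it has become allylic in 12, the isopropenyl group may instead attack the O-protonated dienone, and the chair may discriminate poorly between equatorial and axial acetoxy, eroding the 3',6'-trans relationship. The fallback forms the same C1'–C6' bond at the C10 aldehyde level through an anil and adds the enone afterwards. It sets out from 9: reductive carbonylation (Pd(PPh3)4, CO, Bu3SnH, THF, 50 °C) should give the enal (2E,5R)-3,7-dimethyl-1-oxoocta-2,7-dien-5-yl acetate F1; condensation with aniline (MgSO4, Et2O) gives the imine (2E,5R)-3,7-dimethyl-1-(phenylimino)octa-2,7-dien-5-yl acetate F2; cold concentrated H2SO4 (−20 °C, the classical anil cyclization to α-cyclocitral) and hydrolytic work-up should give (1R,4R)-4-formyl-3,5,5-trimethylcyclohex-2-en-1-yl acetate F3; Wittig olefination with 1-(triphenylphosphoranylidene)propan-2-one (toluene, 80 °C) returns to the route at 12.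

Step 21 (lactol Wittig union). The lactol may dehydrate to the 3-substituted furan, ring opening may be too slow for the ylide lifetime, or the open hydroxy-enal may lose its C9=C10 geometry. The fallback replaces the lactol by an open-chain, silyl-protected enal. It sets out from 32: aminolysis with MeNH(OMe)·HCl/Me3Al should give (2E)-5-[(4R)-4-{[tert-butyl(dimethyl)silyl]oxy}-2,6,6-trimethylcyclohex-1-en-1-yl]-4-hydroxy-3-(hydroxymethyl)-N-methoxy-N-methylpent-2-enamide F4 (amide carbon cis to the hydroxymethyl group); Et3SiCl/imidazole gives its bis(triethylsilyl) ether F5; i-Bu2AlH at −78 °C gives (2E)-5-[(4R)-4-{[tert-butyl(dimethyl)silyl]oxy}-2,6,6-trimethylcyclohex-1-en-1-yl]-4-[(triethylsilyl)oxy]-3-{[(triethylsilyl)oxy]methyl}pent-2-enal F6; Wittig reaction with ylide 34 gives the 8,19-bis(triethylsilyl) ether of 35 F7; HF·pyridine/pyridine at 0 °C, selective for the triethylsilyl ethers, returns to the route at 35.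

Step 19 (alkenylchromium addition). Oxidative addition into the vinylogous-ester C–Br bond may be sluggish, so that protodebromination or reductive dimerisation of 31 competes with addition to the aldehyde. The fallback makes C8–C9 by acylative Stille coupling at the ketone oxidation level. It sets out from 30: Pinnick oxidation (NaClO2, NaH2PO4, 2-methylbut-2-ene) gives [(4R)-4-{[tert-butyl(dimethyl)silyl]oxy}-2,6,6-trimethylcyclohex-1-en-1-yl]acetic acid F8; 1-chloro-N,N,2-trimethylprop-1-en-1-amine gives the acid chloride [(4R)-4-{[tert-butyl(dimethyl)silyl]oxy}-2,6,6-trimethylcyclohex-1-en-1-yl]acetyl chloride F9; 31 with Bu3SnSnBu3 and Pd(PPh3)4 gives 4-(tributylstannyl)furan-2(5H)-one F10; Stille coupling of F9 with F10 (PdCl2(PPh3)2, toluene, 60 °C) gives 4-{[(4R)-4-{[tert-butyl(dimethyl)silyl]oxy}-2,6,6-trimethylcyclohex-1-en-1-yl]acetyl}furan-2(5H)-one F11; Luche reduction (NaBH4, CeCl3, MeOH, −40 °C) of the ketone returns to the route at 32.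

**Further compounds**
F1 | step 7 | (2E,5R)-3,7-dimethyl-1-oxoocta-2,7-dien-5-yl acetate | C=C(C)C[C@@H](OC(C)=O)C/C(C)=C/C=O
F2 | step 7 | (2E,5R)-3,7-dimethyl-1-(phenylimino)octa-2,7-dien-5-yl acetate | C=C(C)C[C@@H](OC(C)=O)C/C(C)=C/C=N/c1ccccc1
F3 | step 7 | (1R,4R)-4-formyl-3,5,5-trimethylcyclohex-2-en-1-yl acetate | O=C[C@H]1C(C)=C[C@H](OC(C)=O)CC1(C)C
F4 | step 21 | (2E)-5-[(4R)-4-{[tert-butyl(dimethyl)silyl]oxy}-2,6,6-trimethylcyclohex-1-en-1-yl]-4-hydroxy-3-(hydroxymethyl)-N-methoxy-N-methylpent-2-enamide | OC\C(=C/C(=O)N(C)OC)C(O)CC1=C(C)C[C@@H](O[Si](C)(C)C(C)(C)C)CC1(C)C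
F5 | step 21 | (2E)-5-[(4R)-4-{[tert-butyl(dimethyl)silyl]oxy}-2,6,6-trimethylcyclohex-1-en-1-yl]-N-methoxy-N-methyl-4-[(triethylsilyl)oxy]-3-{[(triethylsilyl)oxy]methyl}pent-2-enamide | CC[Si](CC)(CC)OC\C(=C/C(=O)N(C)OC)C(O[Si](CC)(CC)CC)CC1=C(C)C[C@@H](O[Si](C)(C)C(C)(C)C)CC1(C)C
F6 | step 21 | (2E)-5-[(4R)-4-{[tert-butyl(dimethyl)silyl]oxy}-2,6,6-trimethylcyclohex-1-en-1-yl]-4-[(triethylsilyl)oxy]-3-{[(triethylsilyl)oxy]methyl}pent-2-enal | CC[Si](CC)(CC)OC\C(=C/C=O)C(O[Si](CC)(CC)CC)CC1=C(C)C[C@@H](O[Si](C)(C)C(C)(C)C)CC1(C)C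
F7 | step 21 | (3R,3'R,6'R)-3,3'-bis{[tert-butyl(dimethyl)silyl]oxy}-8,19-bis[(triethylsilyl)oxy]-7,8-dihydro-β,ε-carotene | CC[Si](CC)(CC)OC\C(=C/C=C/C(C)=C/C=C/C=C(C)/C=C/C=C(C)/C=C/[C@H]1C(C)=C[C@H](O[Si](C)(C)C(C)(C)C)CC1(C)C)C(O[Si](CC)(CC)CC)CC1=C(C)C[C@@H](O[Si](C)(C)C(C)(C)C)CC1(C)C
F8 | step 19 | [(4R)-4-{[tert-butyl(dimethyl)silyl]oxy}-2,6,6-trimethylcyclohex-1-en-1-yl]acetic acid | OC(=O)CC1=C(C)C[C@@H](O[Si](C)(C)C(C)(C)C)CC1(C)C
F9 | step 19 | [(4R)-4-{[tert-butyl(dimethyl)silyl]oxy}-2,6,6-trimethylcyclohex-1-en-1-yl]acetyl chloride | ClC(=O)CC1=C(C)C[C@@H](O[Si](C)(C)C(C)(C)C)CC1(C)C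
F10 | step 19 | 4-(tributylstannyl)furan-2(5H)-one | O=C1C=C([Sn](CCCC)(CCCC)CCCC)CO1
F11 | step 19 | 4-{[(4R)-4-{[tert-butyl(dimethyl)silyl]oxy}-2,6,6-trimethylcyclohex-1-en-1-yl]acetyl}furan-2(5H)-one | O=C1C=C(C(=O)CC2=C(C)C[C@@H](O[Si](C)(C)C(C)(C)C)CC2(C)C)CO1
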